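**Retrosynthetic overview**
1. Target 20 ⇐ 17 by oxidation of the C17 methyl of the C15 isopropenyl group to CO2H (C17 aldehyde 19 in between).
2. 17 ⇐ bis-epoxide 15: the C8–O–C11 tetrahydrofuran across the 14-membered carbocycle and the C7(OH)/C8/C11/C12(OH) tetrad come from one transannular, water-terminated epoxide-opening cascade of the (7S,8S,11S,12S)-7,8:11,12-diepoxide.
3. 15 ⇐ 7E,11E-diene 14 by double Shi epoxidation; C1 (isopropenyl) and C3 (OAc) are set on the ring from enone 11 by Rh-catalysed 1,4-addition and CBS reduction.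
4. Enone 11 (C1=C2) ⇐ keto-aldehyde 10 by intramolecular aldol condensation; 10 ⇐ (S)-(E)-nerolidol 4, which supplies C4 and both E-olefins, by terminal two-carbon homologation and Wacker oxidation.
5. 4 ⇐ (E,E)-farnesol 1 by Sharpless epoxidation and reductive opening. Ring order: carbocycle first (step 9), then the oxolane across it (step 14).

Key step: step 14

Remark (numbering): ring positions follow cembrane numbering. C1 bears the C15(=C16H2)–C17 unit, C3 the acetate, C4/C8/C12 the methyl groups, and the ether oxygen links C8 and C11.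
Assumption: in step 10 the facial sense of the Rh/BINAP addition is taken from the accepted quadrant model (α-si face for (S)-BINAP, which gives 1R here). If the macrocyclic enone responds in the opposite sense, (R)-BINAP is used and nothing else changes.

**Route**

Step 1
Reactants: 1 (2E,6E)-farnesol
Product: 2 (2S,3S)-2,3-epoxyfarnesol
Conditions: Ti(OiPr)4 (10 mol %), L-(+)-diethyl tartrate (12 mol %), t-BuOOH, 4 Å MS, CH2Cl2, −20 °C
Reagents that add atoms: tert-butyl hydroperoxide, CC(C)(C)OO
Why: Sharpless asymmetric epoxidation touches only the allylic-alcohol olefin and, with L-(+)-DET, should give the (2S,3S)-epoxide, whose quaternary C–O bond becomes the C4 carbinol of the target.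

Step 2
Reactants: 2 (2S,3S)-2,3-epoxyfarnesol
Product: 4 (S)-(E)-nerolidol, via 2,3-epoxyfarnesyl iodide 3 (not isolated)
Conditions: PPh3, I2, imidazole, THF, 0 °C; then Zn dust, AcOH, EtOH, 0 °C to rt (same flask)
Reagents that add atoms: none
Why: Garegg-type iodination of the primary alcohol followed by zinc-mediated reductive elimination of the β-alkoxy organozinc opens the epoxide to the tertiary vinyl carbinol without touching the quaternary C–O bond, so the S configuration is retained.

Step 3
Reactants: 4 (S)-(E)-nerolidol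
Product: 5 (S)-(E)-nerolidol triethylsilyl ether
Conditions: TESOTf, 2,6-lutidine, CH2Cl2, −78 to 0 °C
Reagents that add atoms: triethylsilyl trifluoromethanesulfonate, CC[Si](CC)(CC)OS(=O)(=O)C(F)(F)F
Why: Silyl triflate silylation of the tertiary alcohol masks the future C4 oxygen, which must not take part in the key cascade.

Step 4
Reactants: 5 (S)-(E)-nerolidol triethylsilyl ether
Product: 6 (2E,6E,10S)-2,6,10-trimethyl-10-(triethylsilyloxy)dodeca-2,6,11-trien-1-ol
Conditions: SeO2 (0.3 equiv), t-BuOOH, salicylic acid (cat.), CH2Cl2, 0 °C to rt, stopped at partial conversion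
Reagents that add atoms: tert-butyl hydroperoxide, CC(C)(C)OO
Why: Riley-type SeO2 allylic oxidation (ene then [2,3]-shift) should hydroxylate the (E)-methyl of the terminal trisubstituted olefin preferentially and give the E-allylic alcohol; the vinyl group has no allylic hydrogen.

Step 5
Reactants: 6 the allylic alcohol
Product: 7 (3S,6E,10E)-12-bromo-3,7,11-trimethyl-3-(triethylsilyloxy)dodeca-1,6,10-triene
Conditions: CBr4, PPh3, CH2Cl2, −40 to 0 °C
Reagents that add atoms: carbon tetrabromide, BrC(Br)(Br)Br
Why: Appel bromination converts the primary allylic alcohol to the bromide by SN2 at low temperature, without allylic transposition or loss of the E geometry.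

Step 6
Reactants: 7 the allylic bromide
Product: 8 (4E,8E,12S)-4,8,12-trimethyl-12-(triethylsilyloxy)tetradeca-4,8,13-trienenitrile
Conditions: MeCN (5 equiv), n-BuLi (4.5 equiv), THF, −78 °C; then 7, −78 to −40 °C
Reagents that add atoms: acetonitrile (as lithioacetonitrile), CC#N
Why: SN2 alkylation of lithioacetonitrile at the primary allylic carbon adds C14 and C1 (the latter as the nitrile carbon), with excess anion suppressing dialkylation.

Step 7
Reactants: 8 the nitrile
Product: 9 (4E,8E,12S)-4,8,12-trimethyl-12-(triethylsilyloxy)tetradeca-4,8,13-trienal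
Conditions: DIBAL-H, CH2Cl2, −78 °C; aqueous Rochelle salt work-up
Reagents that add atoms: water, O
Why: DIBAL half-reduction stops at the N-aluminio aldimine, which is hydrolysed on work-up to the γ,δ-unsaturated aldehyde (C1).

Step 8
Reactants: 9 the aldehyde
Product: 10 (4E,8E,12S)-4,8,12-trimethyl-13-oxo-12-(triethylsilyloxy)tetradeca-4,8-dienal
Conditions: PdCl2 (10 mol %), CuCl, O2 (1 atm), DMF/H2O 7:1, rt
Reagents that add atoms: water, O
Why: Tsuji–Wacker oxidation acts only on the monosubstituted vinyl group (trisubstituted olefins are inert) and by Markovnikov hydroxypalladation should give the α-silyloxy methyl ketone (C3=O, C2H3).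

Step 9
Reactants: 10 the keto-aldehyde
Product: 11 (1E,4S,7E,11E)-4,8,12-trimethyl-4-(triethylsilyloxy)cyclotetradeca-1,7,11-trien-3-one
Conditions: KOH, EtOH/THF, syringe-pump addition of 10 (final 2 mM), 25 to 40 °C
Reagents that add atoms: none
Why: Intramolecular aldol condensation (Claisen–Schmidt type) under high dilution; the ketone can enolise only at its methyl group (C4 is quaternary), aldol steps are reversible and dehydration to the conjugated E-enone is the sink, which closes the 14-membered ring at C1=C2.

Step 10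
Reactants: 11 the macrocyclic enone
Product: 12 (1R,4S,7E,11E)-1-isopropenyl-4,8,12-trimethyl-4-(triethylsilyloxy)cyclotetradeca-7,11-dien-3-one
Conditions: isopropenylboronic acid pinacol ester, [Rh(OH)(cod)]2 (3 mol %), (S)-BINAP (7 mol %), KOH (cat.), 1,4-dioxane/H2O 10:1, 50 °C
Reagents that add atoms: isopropenylboronic acid pinacol ester, CC(=C)B1OC(C)(C)C(C)(C)O1
Why: Hayashi–Miyaura Rh-catalysed asymmetric 1,4-addition of an alkenylboron reagent to the E-enone; the (S)-BINAP–Rh–alkenyl species should deliver isopropenyl to the face of C1 that gives 1R (catalyst control), and the isolated olefins do not react.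

Step 11
Reactants: 12 the ketone
Product: 13 (1R,3R,4S,7E,11E)-1-isopropenyl-4,8,12-trimethyl-4-(triethylsilyloxy)cyclotetradeca-7,11-dien-3-ol
Conditions: (S)-2-methyl-CBS-oxazaborolidine (0.5 equiv), catecholborane, toluene, −78 to −40 °C
Reagents that add atoms: none
Why: CBS reduction with catecholborane (which does not hydroborate the olefins) should give the 3R alcohol by reagent control, with the quaternary C4 as the large and the C2 methylene as the small ketone substituent.

Step 12
Reactants: 13 the alcohol
Product: 14 (1R,3R,4S,7E,11E)-3-acetoxy-1-isopropenyl-4,8,12-trimethyl-4-(triethylsilyloxy)cyclotetradeca-7,11-diene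
Conditions: Ac2O, pyridine, DMAP (cat.), CH2Cl2, rt
Reagents that add atoms: acetic anhydride, CC(=O)OC(C)=O
Why: DMAP-catalysed acetylation of the only free hydroxyl places the C3 acetate before any other secondary alcohol exists.

Step 13
Reactants: 14 the diene acetate
Product: 15 (1R,3R,4S,7S,8S,11S,12S)-7,8:11,12-bis-epoxide of 14
Conditions: L-fructose-derived (ent-)Shi ketone (0.6 equiv), Oxone (2.6 equiv), K2CO3, Bu4NHSO4 (cat.), Na2B4O7/Na2EDTA buffer (pH 10.5), MeCN/dimethoxymethane 1:2, 0 °C
Reagents that add atoms: potassium peroxymonosulfate (Oxone), OOS(=O)(=O)[O-].[K+]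
Why: Shi epoxidation with the enantiomeric ketone should give the S,S epoxide at each E-trisubstituted olefin by reagent control (the D-fructose ketone gives R,R), while the less nucleophilic 1,1-disubstituted isopropenyl group reacts much more slowly under limited oxidant.

Step 14
Reactants: 15 the bis-epoxide
Product: 17 (1R,3R,4S,7S,8R,11S,12R)-3-acetoxy-8,11-epoxy-1-isopropenyl-4,8,12-trimethylcyclotetradecane-4,7,12-triol, via its 4-O-triethylsilyl ether 16 (not isolated)
Conditions: CSA (0.2 equiv), THF/H2O 5:1, 0 °C; then 1 M HCl added, rt (same flask)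
Reagents that add atoms: water, O
Why: Brønsted acid activates the epoxides; the oxygen of the 11,12-epoxide attacks the tertiary C8 of the protonated 7,8-epoxide from the rear across the ring to give a bicyclic epoxonium ion, which water opens at tertiary C12 (the same product forms if water opens C12 first and the C11 hydroxyl then closes on C8). The closest known reaction type is the acid-triggered, exo-selective epoxide-opening cascade of 1,5-diepoxides to 2,5-disubstituted tetrahydrofurans, together with the transannular epoxide participation seen on hydrolysis of medium-ring diepoxides. Only the oxolane (O, C8, C9, C10, C11) is closed, in the 5-exo-tet mode, and it spans the 14-membered ring as a 2,5-cis ether. C7 and C11 keep the C–O bonds installed by the Shi epoxidation, while C8 and C12 are each inverted once by the stereospecific anti openings, so (7S,8S,11S,12S) becomes (7S,8R,11S,12R). The step needs the cascade to run from O11 to C8 and not in the reverse sense or through the C4 oxygen: the head-to-tail diepoxide makes only this direction both 5-exo and Markovnikov (C8 is tertiary and proximal; the reverse would be 6-endo at C12 or anti-Markovnikov at C11), and the C4 oxygen is silylated and the C3 oxygen acetylated. Acidification then removes the TES group in the same flask.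

Step 15
Reactants: 17 the oxa-bridged triol acetate
Product: 19 the C17 aldehyde (2-substituted acrolein) of 17, via the C17 allylic alcohol 18 (not isolated)
Conditions: SeO2 (0.5 equiv), t-BuOOH, CH2Cl2, rt; then MnO2 (excess), same flask, rt
Reagents that add atoms: tert-butyl hydroperoxide, CC(C)(C)OO
Why: SeO2 allylic oxidation of the only remaining olefin should hydroxylate the isopropenyl methyl (CH3 preferred over the C1 methine), and MnO2, which oxidises only allylic alcohols, converges the alcohol/aldehyde mixture to the enal.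

Step 16
Reactants: 19 the enal
Product: 20 target
Conditions: NaClO2, NaH2PO4, 2-methyl-2-butene, t-BuOH/H2O 4:1, 0 °C to rt
Reagents that add atoms: sodium chlorite, [O-]Cl=O.[Na+]
Why: Pinnick oxidation converts the α-methylene aldehyde to the acrylic acid without touching the acetate, the free alcohols or the ether.

**Compound list**
1 | (2E,6E)-farnesol | OC/C=C(\C)CC/C=C(\C)CCC=C(C)C | starting material
2 | (2S,3S)-2,3-epoxyfarnesol | OC[C@@H]1O[C@@]1(C)CC/C=C(\C)CCC=C(C)C | intermediate
3 | 2,3-epoxyfarnesyl iodide (epoxide configuration of 2) | IC[C@@H]1O[C@@]1(C)CC/C=C(\C)CCC=C(C)C | intermediate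
4 | (S)-(E)-nerolidol, (3S,6E)-3,7,11-trimethyldodeca-1,6,10-trien-3-ol | C=C[C@@](C)(O)CC/C=C(\C)CCC=C(C)C | intermediate
5 | (S)-(E)-nerolidol triethylsilyl ether | C=C[C@@](C)(O[Si](CC)(CC)CC)CC/C=C(\C)CCC=C(C)C | intermediate
6 | (2E,6E,10S)-2,6,10-trimethyl-10-(triethylsilyloxy)dodeca-2,6,11-trien-1-ol | C=C[C@@](C)(O[Si](CC)(CC)CC)CC/C=C(\C)CC/C=C(\C)CO | intermediate
7 | (3S,6E,10E)-12-bromo-3,7,11-trimethyl-3-(triethylsilyloxy)dodeca-1,6,10-triene | C=C[C@@](C)(O[Si](CC)(CC)CC)CC/C=C(\C)CC/C=C(\C)CBr | intermediate
8 | (4E,8E,12S)-4,8,12-trimethyl-12-(triethylsilyloxy)tetradeca-4,8,13-trienenitrile | C=C[C@@](C)(O[Si](CC)(CC)CC)CC/C=C(\C)CC/C=C(\C)CCC#N | intermediate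
9 | (4E,8E,12S)-4,8,12-trimethyl-12-(triethylsilyloxy)tetradeca-4,8,13-trienal | C=C[C@@](C)(O[Si](CC)(CC)CC)CC/C=C(\C)CC/C=C(\C)CCC=O | intermediate
10 | (4E,8E,12S)-4,8,12-trimethyl-13-oxo-12-(triethylsilyloxy)tetradeca-4,8-dienal | CC(=O)[C@@](C)(O[Si](CC)(CC)CC)CC/C=C(\C)CC/C=C(\C)CCC=O | intermediate
11 | (1E,4S,7E,11E)-4,8,12-trimethyl-4-(triethylsilyloxy)cyclotetradeca-1,7,11-trien-3-one (cembrane numbering) | C[C@]1(O[Si](CC)(CC)CC)CC/C=C(\C)CC/C=C(\C)CC/C=C/C1=O | intermediate
12 | (1R,4S,7E,11E)-1-isopropenyl-4,8,12-trimethyl-4-(triethylsilyloxy)cyclotetradeca-7,11-dien-3-one | C[C@]1(O[Si](CC)(CC)CC)CC/C=C(\C)CC/C=C(\C)CC[C@@H](C(C)=C)CC1=O | intermediate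
13 | (1R,3R,4S,7E,11E)-1-isopropenyl-4,8,12-trimethyl-4-(triethylsilyloxy)cyclotetradeca-7,11-dien-3-ol | C[C@]1(O[Si](CC)(CC)CC)CC/C=C(\C)CC/C=C(\C)CC[C@@H](C(C)=C)C[C@H]1O | intermediate
14 | (1R,3R,4S,7E,11E)-3-acetoxy-1-isopropenyl-4,8,12-trimethyl-4-(triethylsilyloxy)cyclotetradeca-7,11-diene | C[C@]1(O[Si](CC)(CC)CC)CC/C=C(\C)CC/C=C(\C)CC[C@@H](C(C)=C)C[C@H]1OC(C)=O | intermediate
15 | (1R,3R,4S,7S,8S,11S,12S)-7,8:11,12-bis-epoxide of 14 | C[C@]1(O[Si](CC)(CC)CC)CC[C@@H]2O[C@@]2(C)CC[C@@H]3O[C@@]3(C)CC[C@@H](C(C)=C)C[C@H]1OC(C)=O | intermediate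
16 | 4-O-triethylsilyl ether of 17 | C=C(C)[C@@H]1CC[C@@](C)(O)[C@@H]2CC[C@@](C)(O2)[C@@H](O)CC[C@](C)(O[Si](CC)(CC)CC)[C@H](OC(C)=O)C1 | intermediate
17 | (1R,3R,4S,7S,8R,11S,12R)-3-acetoxy-8,11-epoxy-1-isopropenyl-4,8,12-trimethylcyclotetradecane-4,7,12-triol | C=C(C)[C@@H]1CC[C@@](C)(O)[C@@H]2CC[C@@](C)(O2)[C@@H](O)CC[C@](C)(O)[C@H](OC(C)=O)C1 | intermediate
18 | C17 allylic alcohol of 17 (1-[3-hydroxyprop-1-en-2-yl] analogue) | C=C(CO)[C@@H]1CC[C@@](C)(O)[C@@H]2CC[C@@](C)(O2)[C@@H](O)CC[C@](C)(O)[C@H](OC(C)=O)C1 | intermediate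
19 | C17 aldehyde of 17 (1-[3-oxoprop-1-en-2-yl] analogue) | C=C(C=O)[C@@H]1CC[C@@](C)(O)[C@@H]2CC[C@@](C)(O2)[C@@H](O)CC[C@](C)(O)[C@H](OC(C)=O)C1 | intermediate
20 | target | C=C(C(=O)O)[C@@H]1CC[C@@](C)(O)[C@@H]2CC[C@@](C)(O2)[C@@H](O)CC[C@](C)(O)[C@H](OC(C)=O)C1 | target

**Step count and risks**

Total steps: 16. Longest linear sequence: 16 steps (from 1).

Steps most likely to fail:

Step 14 (key step). The two epoxides may open in the wrong order: water may capture C8 of the activated 7,8-epoxide before the neighbouring epoxide oxygen does, or the 7,8-epoxide oxygen may attack C12 in the 6-endo sense, which would lead to oxane/oxepane ethers or C8/C11-epimeric oxolanes. The fallback opens one epoxide at a time; it sets out from 14 and comes back at 16. Shi epoxidation of 14 with the same ent-ketone but one equivalent of Oxone, followed by chromatographic separation from the regioisomer, should give the (11S,12S)-11,12-monoepoxide F1. Aqueous HClO4 in THF at 0 °C should open F1 at tertiary C12 with inversion to the (11S,12R)-11,12-diol F2. A second Shi epoxidation of the remaining 7,8-olefin should give the (7S,8S)-epoxy diol F3. CSA in dry CH2Cl2 should then close the oxolane by unambiguous 5-exo attack of the C11 hydroxyl on C8 to give 16, which is desilylated to 17 as in step 14.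

Step 9. Intermolecular aldol oligomerisation and self-condensation of the enolisable aldehyde may outrun ring closure. The fallback closes the same C1=C2 bond by an intramolecular Horner–Wadsworth–Emmons reaction; it sets out from 8 and comes back at 11. Wacker oxidation of nitrile 8 (conditions of step 8) should give the keto nitrile F4. Its kinetic methyl-ketone enolate (LDA, THF, −78 °C) is C-phosphinylated with ClP(OEt)2 and oxidised with H2O2 to the β-ketophosphonate F5. The keto-phosphonate is shielded as its sodium enolate (NaH) while DIBAL-H reduces the nitrile, giving after hydrolysis the aldehyde F6. LiCl/DBU in MeCN at 2 mM should then give 11.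

Step 15. The ene step of the SeO2 oxidation may abstract the C1 methine hydrogen instead of a methyl hydrogen (giving the C1 tertiary alcohol), or the oxidation may stall or over-run. The fallback moves the oxygen in through an epoxide; it sets out from 17 and comes back at 18. mCPBA/NaHCO3 epoxidises the isopropenyl group, the only olefin in 17, to the 15,16-epoxide F7 (both C15 epimers serve). Excess diethylaluminium 2,2,6,6-tetramethylpiperidide in toluene at 0 °C isomerises the epoxide by syn-abstraction of a methyl hydrogen to the allylic alcohol 18, which MnO2 oxidises to 19 as in step 15.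

Further compounds
F1 | step 14 | (11S,12S)-11,12-monoepoxide of 14 | C[C@]1(O[Si](CC)(CC)CC)CC/C=C(\C)CC[C@@H]2O[C@@]2(C)CC[C@@H](C(C)=C)C[C@H]1OC(C)=O
F2 | step 14 | (11S,12R)-11,12-diol from F1 | C[C@]1(O[Si](CC)(CC)CC)CC/C=C(\C)CC[C@H](O)[C@](C)(O)CC[C@@H](C(C)=C)C[C@H]1OC(C)=O
F3 | step 14 | (7S,8S)-7,8-epoxide of F2 | C[C@]1(O[Si](CC)(CC)CC)CC[C@@H]2O[C@@]2(C)CC[C@H](O)[C@](C)(O)CC[C@@H](C(C)=C)C[C@H]1OC(C)=O
F4 | step 9 | (4E,8E,12S)-4,8,12-trimethyl-13-oxo-12-(triethylsilyloxy)tetradeca-4,8-dienenitrile | CC(=O)[C@@](C)(O[Si](CC)(CC)CC)CC/C=C(\C)CC/C=C(\C)CCC#N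
F5 | step 9 | diethyl β-ketophosphonate of F4 (phosphonate on the ketone methyl carbon) | CCOP(=O)(OCC)CC(=O)[C@@](C)(O[Si](CC)(CC)CC)CC/C=C(\C)CC/C=C(\C)CCC#N
F6 | step 9 | aldehyde from F5 (nitrile reduced to CHO) | CCOP(=O)(OCC)CC(=O)[C@@](C)(O[Si](CC)(CC)CC)CC/C=C(\C)CC/C=C(\C)CCC=O
F7 | step 15 | 15,16-epoxide of 17 (C15 epimers) | CC1(CO1)[C@@H]2CC[C@@](C)(O)[C@@H]3CC[C@@](C)(O3)[C@@H](O)CC[C@](C)(O)[C@H](OC(C)=O)C2
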